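**Retrosynthetic overview**
1. Target 25 ⇒ ketol 17 (2α-benzyloxy-4β-hydroxydauc-8-en-6-one): the esters are added late, the C8–C9 oxirane comes from an epoxidation directed by the 6α-OH, and the 6α-OH from a reduction directed by the 4β-OH.
2. Key disconnection of 17: the cyclopentane is cut at C2–C3 and C4–C5 ⇒ bicyclo[5.1.0]octenone 12 (temporary cyclopropane C1–C2–C5, opened in the same step) + enol silane 14 of 3-methylbutan-2-one; a strain-driven formal (3+2) annulation that also converges the C2 epimers of 12.
3. Enabling feature: the ring-fusion bond C1–C5 lies between the oxygen-bearing C2 (donor) and C5, which is α to the C6 oxygen carbon (acceptor when C6 is a ketone), so C1, C2 and C5 can be held as a donor–acceptor cyclopropane; C3–C4(OH)(i-Pr) is the enol of methyl isopropyl ketone.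
4. 12 ⇒ diazoketone 11 (a copper–bis(oxazoline) carbenoid cyclopropanation closes the cycloheptene and the cyclopropane together) ⇒ an acyclic chain with a Z-alkene, from p-xylene by Birch reduction and mono-ozonolysis.
5. Ring order: cycloheptene with the temporary cyclopropane (step 7), then the cyclopentane as the last ring of the carbon skeleton (step 9); the oxirane oxygen is added to C8=C9 afterwards (step 11).

Key step: step 9

Remark: daucane numbering is used for the core (C1 ring-fusion carbon with the angular CH3, C2 CH–O, C3 CH2, C4 C(OH)(i-Pr), C5 ring-fusion CH, C6 CH–O, C7 CH2, C8 C–CH3, C9, C10 CH2); β is the face of the C1 methyl group, α the face of H-5.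
Assumption: the Wittig step gives both enol-ether isomers and both are carried on, because they lead to the C8 epimers of 12, a centre that is ionised in step 9. It is assumed that the copper carbenoid attacks the same alkene face in both; the (S,S)-ligand is written and its mirror image is used if the sense of induction proves opposite.

Step 1
Reactants: 1 p-xylene
Product: 2 1,4-dimethylcyclohexa-1,4-diene
Conditions: Li, NH3 (l), EtOH, Et2O, −78 to −33 °C
Reagents that add atoms: none
Why: Birch reduction; the alkyl-bearing carbons stay sp2, so the skipped diene should carry both methyl groups on its alkenes.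

Step 2
Reactants: 2 1,4-dimethylcyclohexa-1,4-diene
Product: 4 (3Z)-3-methyl-6-oxohept-3-enal, via secondary ozonide 3 (not isolated)
Conditions: O3 (0.9 equiv), CH2Cl2, −78 °C; then Me2S, −78 °C to rt; crude 4 used at once
Reagents that add atoms: ozone [O-][O+]=O
Why: Ozonolysis (Criegee mechanism) of one of the two equivalent trisubstituted alkenes with sub-stoichiometric ozone; the ring fixes the Z geometry of the surviving alkene.

Step 3
Reactants: 4 (3Z)-3-methyl-6-oxohept-3-enal
Product: 5 (3Z)-3-methyl-6-oxohept-3-enoic acid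
Conditions: NaClO2, NaH2PO4, 2-methylbut-2-ene, t-BuOH/H2O, 0 °C
Reagents that add atoms: sodium chlorite [Na+].[O-]Cl=O
Why: Pinnick oxidation takes only the aldehyde and is mild enough that the skipped alkene should not move into conjugation.

Step 4
Reactants: 6 benzyl chloromethyl ether; 7 triphenylphosphine
Product: 8 [(benzyloxy)methyl]triphenylphosphonium chloride
Conditions: toluene, 80 °C
Reagents that add atoms: none
Why: SN2 quaternisation of the phosphine by the reactive α-chloro ether.

Step 5
Reactants: 5 (3Z)-3-methyl-6-oxohept-3-enoic acid; 8 [(benzyloxy)methyl]triphenylphosphonium chloride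
Product: 9 (3Z)-7-(benzyloxy)-3,6-dimethylhepta-3,6-dienoic acid (6E/6Z mixture)
Conditions: 8 (2.5 equiv), NaN(SiMe3)2 (3.5 equiv), THF, −78 to 0 °C, then 5; phosphate buffer (pH 5) work-up at 0 °C
Reagents that add atoms: none
Why: Wittig alkoxymethylenation of the methyl ketone with the carboxylate as a spectator; no stereocentre is formed and the enol-ether geometry is left open.

Step 6
Reactants: 9 (3Z)-7-(benzyloxy)-3,6-dimethylhepta-3,6-dienoic acid
Product: 11 (4Z)-8-(benzyloxy)-1-diazo-4,7-dimethylocta-4,7-dien-2-one, via mixed carbonic anhydride 10 (not isolated)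
Conditions: i-BuOCOCl, Et3N, THF, −15 °C; then CH2N2, Et2O, 0 °C
Reagents that add atoms: diazomethane C=[N+]=[N-]
Why: Acylation of diazomethane by a mixed anhydride (first stage of the Arndt–Eistert sequence) runs under basic conditions, which the acid-labile enol ether tolerates.

Step 7
Reactants: 11 (4Z)-8-(benzyloxy)-1-diazo-4,7-dimethylocta-4,7-dien-2-one
Product: 12 (1S,7R)-8-(benzyloxy)-4,7-dimethylbicyclo[5.1.0]oct-4-en-2-one (C8 epimer mixture; bicyclic C1, C2, C4, C5, C6, C7, C8 = daucane C5, C6, C8, C9, C10, C1, C2)
Conditions: [Cu(MeCN)4]PF6 (5 mol %), 2,2'-(propane-2,2-diyl)bis[(4S)-4-tert-butyl-4,5-dihydro-1,3-oxazole] (6 mol %), CH2Cl2, 25 °C, slow addition of 11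
Reagents that add atoms: none
Why: Intramolecular cyclopropanation of a copper carbenoid with the electron-rich enol ether, helped by the Z-alkene in the tether and by the preference of copper carbenoids for cyclopropanation over C–H insertion; the tether enforces the cis ring fusion, the bis(oxazoline) ligand selects the alkene face and so sets C1 and C7, and C8 follows the enol-ether geometry.

Step 8
Reactants: 13 3-methylbutan-2-one
Product: 14 trimethyl[(3-methylbut-1-en-2-yl)oxy]silane
Conditions: LiN(i-Pr)2, THF, −78 °C; then Me3SiCl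
Reagents that add atoms: chlorotrimethylsilane C[Si](C)(C)Cl
Why: Kinetic deprotonation at the methyl group and O-silylation give the terminal enol silane.

Step 9
Reactants: 12 (1S,7R)-8-(benzyloxy)-4,7-dimethylbicyclo[5.1.0]oct-4-en-2-one; 14 trimethyl[(3-methylbut-1-en-2-yl)oxy]silane
Product: 17 2α-(benzyloxy)-4β-hydroxydauc-8-en-6-one, via oxocarbenium stannyl enolate zwitterion 15 (not isolated), via seco-diketone stannyl enolate 16 (not isolated)
Conditions: SnCl4 (1.1 equiv), 14 (1.5 equiv), CH2Cl2, −78 °C, then −30 °C to let the aldol closure equilibrate; aq. NaHCO3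
Reagents that add atoms: none
Why: SnCl4 binds the ketone of 12 and the strained push–pull cyclopropane bond C2–C5 (benzyloxy donor on C2, carbonyl acceptor next to C5, aligned with the C=O π system) ionises to zwitterion 15, a regiodefined C5=C6 stannyl enolate with a benzyl oxocarbenium ion on C1; the CH2 terminus of 14 adds to the oxocarbenium carbon (Mukaiyama-type, C2–C3 bond, Me3SiCl lost) to give 16, whose enolate then attacks the new isopropyl ketone (C4–C5 bond). The closest known reaction type is the Lewis-acid-promoted formal (3+2) annulation of 2-alkoxycyclopropyl ketones (donor–acceptor cyclopropanes) with enol silyl ethers. The cyclopentane closes in the aldol event in a 5-(enolexo)-exo-trig mode, and the release of cyclopropane strain in the first event drives the sequence. C1 is carried over unchanged from 12; C2 should arise by attack of 14 anti to the departing C5 on the oxocarbenium ion whose benzyloxy group points away from the seven-membered ring (net inversion of the exo epimer), and since ring opening is reversible both C8 epimers of 12 should be funnelled through this one pathway. C4 and C5 are set in the aldol closure, which is reversible for a ketone acceptor under SnCl4, so the chelated stannyl aldolate with O4 cis to the C6 carbonyl, the isopropyl group on the face away from the angular methyl group and a trans ring fusion is expected to accumulate even if the kinetic closure is cis. The step needs cleavage of the external and not the ring-fusion cyclopropane bond (secured by the donor and acceptor at its two ends) and an enolate on the C5 side only (secured by the cyclopropane, which never lets the C7 enolate form); the C8=C9 alkene is a spectator because Markovnikov attack on the oxocarbenium ion would need a four-membered ring.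

Step 10
Reactants: 17 2α-(benzyloxy)-4β-hydroxydauc-8-en-6-one
Product: 18 2α-(benzyloxy)dauc-8-ene-4β,6α-diol
Conditions: Me4NBH(OAc)3, MeCN/AcOH (1:1), −20 °C
Reagents that add atoms: none
Why: Hydroxyl-directed Evans–Saksena reduction; the acetoxyborohydride bound to the 4β-OH delivers hydride to the β face of C6, giving the 6α-alcohol (anti-1,3-diol).

Step 11
Reactants: 18 2α-(benzyloxy)dauc-8-ene-4β,6α-diol
Product: 19 2α-(benzyloxy)-8α,9α-epoxydaucane-4β,6α-diol
Conditions: VO(acac)2 (5 mol %), t-BuOOH, CH2Cl2, 0 °C to rt
Reagents that add atoms: tert-butyl hydroperoxide CC(C)(C)OO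
Why: Vanadium-catalysed hydroxyl-directed epoxidation; the homoallylic 6α-OH binds the vanadium peroxide and delivers oxygen to the α face of C8=C9, while the tertiary 4β-OH is too remote to compete.

Step 12
Reactants: 19 2α-(benzyloxy)-8α,9α-epoxydaucane-4β,6α-diol; 20 4-acetoxy-3-methoxybenzoic acid
Product: 22 2α-(benzyloxy)-8α,9α-epoxy-4β-hydroxydaucan-6α-yl 4-acetoxy-3-methoxybenzoate, via O-acylisourea 21 (not isolated)
Conditions: EDC·HCl, DMAP, CH2Cl2, 0 °C to rt
Reagents that add atoms: none
Why: Steglich esterification under neutral conditions that spare the epoxide; only the secondary 6α-OH is acylated, the tertiary 4β-OH is not.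

Step 13
Reactants: 22 2α-(benzyloxy)-8α,9α-epoxy-4β-hydroxydaucan-6α-yl 4-acetoxy-3-methoxybenzoate
Product: 23 8α,9α-epoxy-2α,4β-dihydroxydaucan-6α-yl 4-acetoxy-3-methoxybenzoate
Conditions: H2 (1 atm), Pd/C, EtOAc, rt
Reagents that add atoms: none
Why: Hydrogenolysis of the benzyl ether; no alkene is left, and the trialkyl epoxide and both esters should be inert.

Step 14
Reactants: 23 8α,9α-epoxy-2α,4β-dihydroxydaucan-6α-yl 4-acetoxy-3-methoxybenzoate
Product: 24 2α-acetoxy-8α,9α-epoxy-4β-hydroxydaucan-6α-yl 4-acetoxy-3-methoxybenzoate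
Conditions: Ac2O, pyridine, DMAP (cat.), CH2Cl2, 0 °C to rt
Reagents that add atoms: acetic anhydride CC(=O)OC(C)=O
Why: DMAP-catalysed acetylation of the secondary 2α-OH; the tertiary 4β-OH should stay free under these mild conditions.

Step 15
Reactants: 24 2α-acetoxy-8α,9α-epoxy-4β-hydroxydaucan-6α-yl 4-acetoxy-3-methoxybenzoate
Product: 25 2α-acetoxy-8α,9α-epoxy-4β-hydroxydaucan-6α-yl 4-hydroxy-3-methoxybenzoate (target)
Conditions: pyrrolidine (3 equiv), CH2Cl2, 0 °C to rt
Reagents that add atoms: none
Why: Chemoselective aminolysis; the aryl acetate (phenoxide leaving group) should react far faster than the hindered alkyl acetate or the alkyl benzoate.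

**Compound list**
1 | p-xylene | Cc1ccc(C)cc1 | starting material
2 | 1,4-dimethylcyclohexa-1,4-diene | CC1=CCC(C)=CC1 | intermediate
3 | 1,4-dimethyl-7,8,9-trioxabicyclo[4.2.1]non-3-ene (secondary ozonide of 2, racemic) | CC1=CCC2(C)OOC(C1)O2 | intermediate (not isolated)
4 | (3Z)-3-methyl-6-oxohept-3-enal | CC(=O)C/C=C(C)\CC=O | intermediate
5 | (3Z)-3-methyl-6-oxohept-3-enoic acid | CC(=O)C/C=C(C)\CC(=O)O | intermediate
6 | benzyl chloromethyl ether | ClCOCc1ccccc1 | starting material
7 | triphenylphosphine | c1ccc(cc1)P(c1ccccc1)c1ccccc1 | starting material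
8 | [(benzyloxy)methyl]triphenylphosphonium chloride | [Cl-].c1ccc(cc1)[P+](COCc1ccccc1)(c1ccccc1)c1ccccc1 | intermediate
9 | (3Z)-7-(benzyloxy)-3,6-dimethylhepta-3,6-dienoic acid (6E/6Z mixture) | OC(=O)C/C(C)=C\CC(C)=COCc1ccccc1 | intermediate
10 | mixed isobutyl carbonic anhydride of 9 | CC(C)COC(=O)OC(=O)C/C(C)=C\CC(C)=COCc1ccccc1 | intermediate (not isolated)
11 | (4Z)-8-(benzyloxy)-1-diazo-4,7-dimethylocta-4,7-dien-2-one (7E/7Z mixture) | [N-]=[N+]=CC(=O)C/C(C)=C\CC(C)=COCc1ccccc1 | intermediate
12 | (1S,7R)-8-(benzyloxy)-4,7-dimethylbicyclo[5.1.0]oct-4-en-2-one (C8 epimer mixture) | O=C1CC(C)=CC[C@@]2(C)C(OCc3ccccc3)[C@@H]12 | intermediate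
13 | 3-methylbutan-2-one | CC(=O)C(C)C | starting material
14 | trimethyl[(3-methylbut-1-en-2-yl)oxy]silane | C=C(O[Si](C)(C)C)C(C)C | intermediate
15 | zwitterion from 12 and SnCl4: C5=C6 tetrachlorostannate enolate with a benzyl oxocarbenium ion on C1 (C1 as in 12) | C[C@@]1(C=[O+]Cc2ccccc2)CC=C(C)CC(O[Sn-](Cl)(Cl)(Cl)Cl)=C1 | intermediate (not isolated)
16 | trichlorostannyl enolate of 3-[1-(benzyloxy)-4-methyl-3-oxopentyl]-3,6-dimethylcyclohept-5-en-1-one (4,5-seco form of 17; C1 and C2 as in 17) | CC(C)C(=O)C[C@H](OCc1ccccc1)[C@]1(C)CC=C(C)CC(O[Sn](Cl)(Cl)Cl)=C1 | intermediate (not isolated)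
17 | 2α-(benzyloxy)-4β-hydroxydauc-8-en-6-one (1β-CH3, 5α-H, 4α-isopropyl) | O=C1CC(C)=CC[C@@]2(C)[C@@H](OCc3ccccc3)C[C@@](O)(C(C)C)[C@H]12 | intermediate
18 | 2α-(benzyloxy)dauc-8-ene-4β,6α-diol | O[C@H]1CC(C)=CC[C@@]2(C)[C@@H](OCc3ccccc3)C[C@@](O)(C(C)C)[C@H]12 | intermediate
19 | 2α-(benzyloxy)-8α,9α-epoxydaucane-4β,6α-diol | O[C@H]1C[C@@]2(C)O[C@H]2C[C@@]2(C)[C@@H](OCc3ccccc3)C[C@@](O)(C(C)C)[C@H]12 | intermediate
20 | 4-acetoxy-3-methoxybenzoic acid | COc1cc(C(=O)O)ccc1OC(C)=O | starting material
21 | O-acylisourea from 20 and EDC | CCN=C(NCCCN(C)C)OC(=O)c1ccc(OC(C)=O)c(OC)c1 | intermediate (not isolated)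
22 | 2α-(benzyloxy)-8α,9α-epoxy-4β-hydroxydaucan-6α-yl 4-acetoxy-3-methoxybenzoate | COc1cc(C(=O)O[C@H]2C[C@@]3(C)O[C@H]3C[C@@]3(C)[C@@H](OCc4ccccc4)C[C@@](O)(C(C)C)[C@H]23)ccc1OC(C)=O | intermediate
23 | 8α,9α-epoxy-2α,4β-dihydroxydaucan-6α-yl 4-acetoxy-3-methoxybenzoate | COc1cc(C(=O)O[C@H]2C[C@@]3(C)O[C@H]3C[C@@]3(C)[C@@H](O)C[C@@](O)(C(C)C)[C@H]23)ccc1OC(C)=O | intermediate
24 | 2α-acetoxy-8α,9α-epoxy-4β-hydroxydaucan-6α-yl 4-acetoxy-3-methoxybenzoate | COc1cc(C(=O)O[C@H]2C[C@@]3(C)O[C@H]3C[C@@]3(C)[C@@H](OC(C)=O)C[C@@](O)(C(C)C)[C@H]23)ccc1OC(C)=O | intermediate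
25 | 2α-acetoxy-8α,9α-epoxy-4β-hydroxydaucan-6α-yl 4-hydroxy-3-methoxybenzoate | COc1cc(C(=O)O[C@H]2C[C@@]3(C)O[C@H]3C[C@@]3(C)[C@@H](OC(C)=O)C[C@@](O)(C(C)C)[C@H]23)ccc1O | target

**Step count and risks**
Total step count: 15. Longest linear sequence: 13 steps (1, 2, 3, 5, 6, 7, 9, 10, 11, 12, 13, 14, 15).

Steps most likely to fail:

1. Step 9. The enol silane may add to the oxocarbenium ion from both faces, so that control at C2 is lost. A second concern is an aldol closure that stays at the kinetic cis-fused aldolate; the ring-fusion outcome rests on a thermodynamic preference that is not certain, and the only remedy offered is to return isolated cis-fused aldol to the SnCl4 conditions for retro-aldol recycling. The fallback deals with C2 and moves its control from the C–C bond formation to a hydroxyl-directed hydride delivery. It sets out from 23 and comes back to 23. The C2 mixture is carried through steps 10 to 13, none of which touches C2. The C2 epimers of 23 are oxidised with Dess–Martin periodinane (CH2Cl2, NaHCO3) to the single ketone 8α,9α-epoxy-4β-hydroxy-2-oxodaucan-6α-yl 4-acetoxy-3-methoxybenzoate F1. Me4NBH(OAc)3 (MeCN/AcOH, −20 °C) should then deliver hydride from the 4β-hydroxyl group to the β face of C2 and return 23 with the 2α-hydroxyl group only (anti-1,3-diol).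

2. Step 7. The seven-membered ring closure by the carbenoid may lose to carbene dimerisation, or the two enol-ether isomers may be discriminated poorly. The fallback closes the cycloheptene by metathesis after an intermolecular cyclopropanation; it sets out from 8 and comes back at 12. The ylide from 8 is condensed with pent-4-en-2-one to give the enol ether {[(2-methylpenta-1,4-dien-1-yl)oxy]methyl}benzene F2. 3-Methylbut-3-enoic acid is converted through its mixed anhydride and CH2N2 into 1-diazo-4-methylpent-4-en-2-one F3. Cyclopropanation of F2 with F3 under the same [Cu(MeCN)4]PF6–bis(oxazoline) catalyst gives 1-[3-(benzyloxy)-2-methyl-2-(prop-2-en-1-yl)cyclopropyl]-3-methylbut-3-en-1-one F4; only the isomers with the acyl group cis to the allyl group are taken on. Ring-closing metathesis with the second-generation Grubbs catalyst (CH2Cl2, 40 °C) then forms the trisubstituted C4=C5 alkene of 12.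

3. Step 5. The ylide may deprotonate the doubly activated methylene between the ketone and the alkene, which would cause alkene migration and low conversion, and it gives both enol-ether isomers. The fallback is a two-stage Horner–Wittig olefination; it sets out from 5 and 6 and comes back at 9. Arbuzov reaction of 6 with ethyl diphenylphosphinite gives [(benzyloxy)methyl]diphenylphosphine oxide F5. Its lithio derivative (LiN(i-Pr)2, THF, −78 °C, where carbonyl addition should outrun proton transfer) adds to the ketone of the lithium carboxylate of 5 and gives the β-hydroxy phosphine oxide (3Z)-7-(benzyloxy)-7-(diphenylphosphoryl)-6-hydroxy-3,6-dimethylhept-3-enoic acid F6. The diastereomers of F6 are separated, and KH in DMF triggers the stereospecific syn elimination to 9 as a single enol-ether isomer, which also removes the E/Z question from step 7.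

**Further compounds**
F1 | step 9 | 8α,9α-epoxy-4β-hydroxy-2-oxodaucan-6α-yl 4-acetoxy-3-methoxybenzoate | COc1cc(C(=O)O[C@H]2C[C@@]3(C)O[C@H]3C[C@@]3(C)C(=O)C[C@@](O)(C(C)C)[C@H]23)ccc1OC(C)=O
F2 | step 7 | {[(2-methylpenta-1,4-dien-1-yl)oxy]methyl}benzene (E/Z mixture) | C=CCC(C)=COCc1ccccc1
F3 | step 7 | 1-diazo-4-methylpent-4-en-2-one | C=C(C)CC(=O)C=[N+]=[N-]
F4 | step 7 | 1-[3-(benzyloxy)-2-methyl-2-(prop-2-en-1-yl)cyclopropyl]-3-methylbut-3-en-1-one (acyl cis to allyl; ring carbons configured as C1 and C7 of 12) | C=C(C)CC(=O)[C@@H]1C(OCc2ccccc2)[C@]1(C)CC=C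
F5 | step 5 | [(benzyloxy)methyl]diphenylphosphine oxide | O=P(COCc1ccccc1)(c1ccccc1)c1ccccc1
F6 | step 5 | (3Z)-7-(benzyloxy)-7-(diphenylphosphoryl)-6-hydroxy-3,6-dimethylhept-3-enoic acid (separated diastereomers) | OC(=O)C/C(C)=C\CC(C)(O)C(OCc1ccccc1)P(=O)(c1ccccc1)c1ccccc1
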